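**Retrosynthetic overview**
1. Feature: in ring B (C5, C6, C7, C8, C9, C10) the C7 isopropenyl group and the C8 oxygen are vicinal and trans, and C8–O is cis to C9–O. This isopulegol unit is opened at C7–C8 to a prenyl group on C5 and an aldehyde at C8 (Lewis-acid carbonyl-ene).
2. Ene precursor 19 carries O9 tied to C2 as a bridged methyl ketal, which locks ring A with the side chain axial and lets O8/O9 chelate Me2AlCl. After the ene step O8 is acetylated, the ketal opened and O9 tigloylated.
3. 19 ⇐ C9 acyl dithiane 16 (Felkin–Anh reduction sets C9) ⇐ bridged lactol 11 (closure onto the C2 hydroxyl sets C10) ⇐ ketone 8.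
4. 8 ⇐ (S)-carvone: Criegee degradation of the isopropenyl group to the C2 oxygen, then Me2CuLi and prenyl bromide set C4 and C5.
5. Ring order: ring A (C1–C5, C10) is the carvone ring; ring B is closed in the key step, three steps before the end.

Key step: step 12

Remark: target atom numbers are used for all intermediates; β is the face of the C4 and C5 methyl groups and of H-10, α the face of O8 and O9. A C9 ester cannot chelate and would sit axial beside C4, and an α-silyloxy group at C2 would be syn-axial to the C10 side chain in the chair the cyclisation needs, so the two oxygens are joined through C2 instead (ketal 19).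

**Step 1**
Reactants: 1 (S)-carvone
Product: 3 (5S)-5-acetoxy-2-methylcyclohex-2-en-1-one, via methoxy hydroperoxide 2 (not isolated)
Conditions: O3, CH2Cl2/MeOH, −78 °C; then Ac2O, Et3N, DMAP (cat.), CH2Cl2, 0 → 23 °C
Reagents that add atoms: ozone [O-][O+]=O; methanol CO
Why: Ozone cleaves the electron-rich isopropenyl alkene and leaves the enone, methanol traps the carbonyl oxide as 2, and O-acetylation of 2 triggers the Criegee rearrangement in which the ring carbon migrates from carbon to oxygen with retention, so the C2 oxygen takes the carvone configuration.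

**Step 2**
Reactants: 3 (5S)-5-acetoxy-2-methylcyclohex-2-en-1-one
Product: 4 (5S)-5-hydroxy-2-methylcyclohex-2-en-1-one
Conditions: K2CO3 (0.2 equiv), MeOH, 0 °C
Reagents that add atoms: none
Why: Carbonate-catalysed methanolysis (transesterification) frees the alcohol at 0 °C, cold enough that E1cB loss of the β-oxygen from the enone should not compete; no stereocentre is touched.

**Step 3**
Reactants: 4 (5S)-5-hydroxy-2-methylcyclohex-2-en-1-one
Product: 5 (5S)-5-(tert-butyldimethylsilyloxy)-2-methylcyclohex-2-en-1-one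
Conditions: TBSCl, imidazole, DMF, 23 °C
Reagents that add atoms: tert-butyldimethylsilyl chloride CC(C)(C)[Si](C)(C)Cl
Why: Imidazole-promoted silylation (Corey conditions) gives an ether that survives cuprate and ylide chemistry and is a poor leaving group from the enolates of steps 4 and 5.

**Step 4**
Reactants: 5 (5S)-5-(tert-butyldimethylsilyloxy)-2-methylcyclohex-2-en-1-one; 6 prenyl bromide
Product: 8 (2R,3S,5S)-5-(tert-butyldimethylsilyloxy)-2,3-dimethyl-2-(3-methylbut-2-enyl)cyclohexan-1-one, via lithium enolate 7 (not isolated)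
Conditions: Me2CuLi (from MeLi and CuI), Et2O, −78 → −30 °C; then 6, HMPA, THF, −30 → 0 °C
Reagents that add atoms: lithium dimethylcuprate [Li+].C[Cu-]C
Why: Tandem cuprate conjugate addition and enolate alkylation: methyl should add to C4 trans to the C2 silyloxy group (axial attack on the half-chair, the known trans-3,5 preference of 5-substituted cyclohexenones), and the regiodefined enolate 7 should take prenyl bromide at C5 on the face away from the new C4 methyl, which leaves the two methyl groups cis.

**Step 5**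
Reactants: 8 (2R,3S,5S)-5-(tert-butyldimethylsilyloxy)-2,3-dimethyl-2-(3-methylbut-2-enyl)cyclohexan-1-one
Product: 9 methyl enol ether tert-butyl-[5-(methoxymethylidene)-3,4-dimethyl-4-(3-methylbut-2-enyl)cyclohexyl]oxy-dimethylsilane (E/Z mixture)
Conditions: Ph3P(CH2OMe)Cl, KN(SiMe3)2, THF, 0 °C; then 8, 0 → 45 °C
Reagents that add atoms: (methoxymethylidene)triphenylphosphorane COC=P(c1ccccc1)(c1ccccc1)c1ccccc1
Why: Wittig methoxymethylenation with the small, reactive ylide Ph3P=CHOMe is the usual one-carbon homologation of α-quaternary cyclohexanones and brings in C9; the E/Z mixture is of no consequence.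

**Step 6**
Reactants: 9 methyl enol ether
Product: 11 bridged lactol 2,3-dimethyl-2-(3-methylbut-2-enyl)-6-oxabicyclo[3.2.1]octan-7-ol, via hydroxy aldehyde 10 (not isolated)
Conditions: 1 M aq. HCl, THF, 23 → 40 °C; then K2CO3, MeOH, 23 °C
Reagents that add atoms: water O
Why: Acid hydrolyses the enol ether and the silyl ether to the γ-hydroxy aldehyde 10, and equilibration at C10 through the enol or enolate should drain both epimers into lactol 11, because only the epimer with the formyl group cis to the C2 oxygen (H-10 β) can close the oxabicyclo[3.2.1]octane, so C10 is set under thermodynamic control.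

**Step 7**
Reactants: 11 bridged lactol; 12 1,3-dithiane
Product: 14 diol 3-[1,3-dithian-2-yl(hydroxy)methyl]-4,5-dimethyl-4-(3-methylbut-2-enyl)cyclohexan-1-ol (C9 epimers), via 2-lithio-1,3-dithiane 13 (not isolated)
Conditions: 12, n-BuLi, THF, −30 °C; then 11, −78 → 0 °C; aq. NH4Cl
Reagents that add atoms: none
Why: Corey–Seebach addition: the lithium lactolate opens to the aldehyde and 13 adds to it, bringing in C8 as a masked formyl group; the C9 configuration formed here does not matter because C9 is oxidised in step 8.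

**Step 8**
Reactants: 14 diol
Product: 15 diketone 3-(1,3-dithiane-2-carbonyl)-4,5-dimethyl-4-(3-methylbut-2-enyl)cyclohexan-1-one
Conditions: (COCl)2, DMSO, CH2Cl2, −78 °C; then Et3N, −78 → −20 °C
Reagents that add atoms: none
Why: Swern oxidation of both secondary alcohols; the dithiane is inert at −78 °C, and the acyl dithiane, whose most acidic hydrogen is on C8, should not enolise toward C10.

**Step 9**
Reactants: 15 diketone
Product: 16 keto ketal [5,5-dimethoxy-2,3-dimethyl-2-(3-methylbut-2-enyl)cyclohexyl](1,3-dithian-2-yl)methanone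
Conditions: HC(OMe)3, MeOH, PPTS (cat.), 23 °C
Reagents that add atoms: trimethyl orthoformate COC(OC)OC; methanol CO
Why: Acid-catalysed ketalisation with an orthoformate as water scavenger should be chemoselective for the unhindered ring ketone, the acyl dithiane carbonyl being flanked by two branched carbons.

**Step 10**
Reactants: 16 keto ketal
Product: 18 bridged methyl ketal 2-[5-methoxy-2,3-dimethyl-2-(3-methylbut-2-enyl)-6-oxabicyclo[3.2.1]octan-7-yl]-1,3-dithiane, via carbinol 17 (not isolated)
Conditions: NaBH4, MeOH/THF, 0 °C; then PPTS (cat.), 4 Å MS, CH2Cl2, 23 °C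
Reagents that add atoms: none
Why: Felkin–Anh reduction: hydride should attack the C9 ketone anti to the quaternary C5 with the dithianyl group beside H-10, which gives the (9S) carbinol 17, and mild acid then exchanges one methoxy group for O9 (intramolecular transketalisation), which is possible because the side chain and the C2–O bond are both axial on the α face.

**Step 11**
Reactants: 18 bridged methyl ketal dithiane
Product: 19 aldehyde 5-methoxy-2,3-dimethyl-2-(3-methylbut-2-enyl)-6-oxabicyclo[3.2.1]octane-7-carbaldehyde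
Conditions: MeI, CaCO3, MeCN/H2O (9:1), 45 °C
Reagents that add atoms: water O
Why: Alkylative dithiane hydrolysis: S-methylation turns the dithiane into a leaving group and water releases the aldehyde under CaCO3 buffering, which should spare the ketal, the alkene and the epimerisable α-alkoxy aldehyde.

**Step 12**
Reactants: 19 aldehyde 5-methoxy-2,3-dimethyl-2-(3-methylbut-2-enyl)-6-oxabicyclo[3.2.1]octane-7-carbaldehyde
Product: 20 ene product 2β-methoxy-2α,9α-epoxy-10βH-eremophil-11-en-8α-ol
Conditions: Me2AlCl (2.5 equiv), CH2Cl2, −78 °C; aq. NaHCO3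
Reagents that add atoms: none
Why: Me2AlCl in excess should bind the aldehyde oxygen O8 and the adjacent ring-ether oxygen O9 as a five-membered cationic chelate, and C7 of the prenyl alkene then attacks C8 while a methyl hydrogen on C11 passes to O8 and the double bond moves into the isopropenyl position; this is a type-one intramolecular carbonyl-ene reaction, closest known in the Lewis-acid cyclisation of citronellal to isopulegol and in chelation-controlled additions to α-alkoxy aldehydes. Ring B closes as a six-membered carbocycle by C7–C8 bonding through a chair-like transition state, exo with respect to both the C8=O8 and the C7=C11 π bonds. C8 is controlled by the chelate: O8 is held syn to O9, the tether lets the alkene reach only one face of that rotamer, and the hydroxyl should therefore come out equatorial, α and cis to O9. C7 is controlled by the chair: the isopropylidene terminus sits equatorial, away from the axial C5–C4 bond and from O9, so the isopropenyl group should end β and trans to O8. The step needs the one chair in which O9 is axial on the new ring and the C5 methyl equatorial, and it needs the aldehyde to react before the ketal; the oxabicyclo[3.2.1]octane secures the first by holding the C10 side chain axial on ring A with O9 over C2, and the second is helped by −78 °C and by the fact that loss of methoxide would require a bridgehead (anti-Bredt) oxocarbenium ion.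

**Step 13**
Reactants: 20 ene product
Product: 21 acetate 8α-acetoxy-2β-methoxy-2α,9α-epoxy-10βH-eremophil-11-ene
Conditions: Ac2O, DMAP (cat.), pyridine, CH2Cl2, 0 → 23 °C
Reagents that add atoms: acetic anhydride CC(=O)OC(C)=O
Why: DMAP-catalysed acetylation of the equatorial C8 hydroxyl while O9 is still held in the ketal, which differentiates the two oxygens without a separate protecting group.

**Step 14**
Reactants: 21 acetate
Product: 22 hydroxy ketone 8α-acetoxy-9α-hydroxy-10βH-eremophil-11-en-2-one (in equilibrium with its 2,9-hemiketal)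
Conditions: 0.5 M aq. HCl, THF, 23 °C
Reagents that add atoms: water O
Why: Acid-catalysed ketal hydrolysis by C2–O9 cleavage frees the C2 ketone and the C9 hydroxyl, which should rest largely as the hemiketal and so are kept from taking over the neighbouring acetyl group.

**Step 15**
Reactants: 22 hydroxy ketone; 23 tigloyl chloride
Product: 24 target 8α-acetoxy-9α-tigloyloxy-10βH-eremophil-11-en-2-one
Conditions: 23, DMAP, pyridine, CH2Cl2, 0 → 40 °C
Reagents that add atoms: none
Why: DMAP-catalysed acylation with the acid chloride traps the open hydroxy ketone form at O9 and so drains the hemiketal, leaving the C2 ketone free; no stereocentre is touched and the E geometry of the tiglate is retained.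

**Compound list**
1 | (S)-carvone | CC(=C)[C@H]1CC=C(C)C(=O)C1 | starting material
2 | 5-(1-hydroperoxy-1-methoxyethyl)-2-methylcyclohex-2-en-1-one (epimers at the peroxy carbon) | CC(OC)(OO)[C@H]1CC=C(C)C(=O)C1 | intermediate (not isolated)
3 | (5S)-5-acetoxy-2-methylcyclohex-2-en-1-one | CC(=O)O[C@H]1CC=C(C)C(=O)C1 | intermediate
4 | (5S)-5-hydroxy-2-methylcyclohex-2-en-1-one | O[C@H]1CC=C(C)C(=O)C1 | intermediate
5 | (5S)-5-(tert-butyldimethylsilyloxy)-2-methylcyclohex-2-en-1-one | CC(C)(C)[Si](C)(C)O[C@H]1CC=C(C)C(=O)C1 | intermediate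
6 | prenyl bromide (1-bromo-3-methylbut-2-ene) | CC(C)=CCBr | starting material
7 | lithium (3S,5S)-5-(tert-butyldimethylsilyloxy)-2,3-dimethylcyclohex-1-en-1-olate | [Li]OC1=C(C)[C@@H](C)C[C@H](O[Si](C)(C)C(C)(C)C)C1 | intermediate (not isolated)
8 | (2R,3S,5S)-5-(tert-butyldimethylsilyloxy)-2,3-dimethyl-2-(3-methylbut-2-enyl)cyclohexan-1-one (C4 and C5 methyls cis, C4 methyl trans to C2–O) | CC(C)=CC[C@@]1(C)C(=O)C[C@@H](O[Si](C)(C)C(C)(C)C)C[C@@H]1C | intermediate
9 | tert-butyl-[5-(methoxymethylidene)-3,4-dimethyl-4-(3-methylbut-2-enyl)cyclohexyl]oxy-dimethylsilane, E/Z mixture, ring centres as in 8 | CC(C)=CC[C@@]1(C)C(=COC)C[C@@H](O[Si](C)(C)C(C)(C)C)C[C@@H]1C | intermediate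
10 | 5-hydroxy-2,3-dimethyl-2-(3-methylbut-2-enyl)cyclohexane-1-carbaldehyde, both C10 epimers | CC(C)=CC[C@@]1(C)C(C=O)C[C@@H](O)C[C@@H]1C | intermediate (not isolated)
11 | 2,3-dimethyl-2-(3-methylbut-2-enyl)-6-oxabicyclo[3.2.1]octan-7-ol (H-10 β; lactol anomers) | CC(C)=CC[C@@]1(C)[C@@H]2C[C@H](C[C@@H]1C)OC2O | intermediate
12 | 1,3-dithiane | C1CSCSC1 | starting material
13 | 2-lithio-1,3-dithiane | [Li]C1SCCCS1 | intermediate (not isolated)
14 | 3-[1,3-dithian-2-yl(hydroxy)methyl]-4,5-dimethyl-4-(3-methylbut-2-enyl)cyclohexan-1-ol, C9 epimers | CC(C)=CC[C@@]1(C)[C@H](C[C@@H](O)C[C@@H]1C)C(O)C1SCCCS1 | intermediate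
15 | 3-(1,3-dithiane-2-carbonyl)-4,5-dimethyl-4-(3-methylbut-2-enyl)cyclohexan-1-one | CC(C)=CC[C@@]1(C)[C@H](CC(=O)C[C@@H]1C)C(=O)C1SCCCS1 | intermediate
16 | [5,5-dimethoxy-2,3-dimethyl-2-(3-methylbut-2-enyl)cyclohexyl](1,3-dithian-2-yl)methanone | CC(C)=CC[C@@]1(C)[C@H](CC(OC)(OC)C[C@@H]1C)C(=O)C1SCCCS1 | intermediate
17 | (S)-[5,5-dimethoxy-2,3-dimethyl-2-(3-methylbut-2-enyl)cyclohexyl](1,3-dithian-2-yl)methanol | CC(C)=CC[C@@]1(C)[C@H](CC(OC)(OC)C[C@@H]1C)[C@H](O)C1SCCCS1 | intermediate (not isolated)
18 | 2-[5-methoxy-2,3-dimethyl-2-(3-methylbut-2-enyl)-6-oxabicyclo[3.2.1]octan-7-yl]-1,3-dithiane (O9 bridging to C2 on the α face) | CC(C)=CC[C@@]1(C)[C@@H]2C[C@](OC)(C[C@@H]1C)O[C@@H]2C1SCCCS1 | intermediate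
19 | 5-methoxy-2,3-dimethyl-2-(3-methylbut-2-enyl)-6-oxabicyclo[3.2.1]octane-7-carbaldehyde (ene precursor) | CC(C)=CC[C@@]1(C)[C@@H]2C[C@](OC)(C[C@@H]1C)O[C@@H]2C=O | intermediate
20 | 2β-methoxy-2α,9α-epoxy-10βH-eremophil-11-en-8α-ol (ene product; 7β-isopropenyl) | C=C(C)[C@H]1C[C@@]2(C)[C@@H]3C[C@](OC)(C[C@@H]2C)O[C@@H]3[C@@H]1O | intermediate
21 | 8α-acetoxy-2β-methoxy-2α,9α-epoxy-10βH-eremophil-11-ene | C=C(C)[C@H]1C[C@@]2(C)[C@@H]3C[C@](OC)(C[C@@H]2C)O[C@@H]3[C@@H]1OC(C)=O | intermediate
22 | 8α-acetoxy-9α-hydroxy-10βH-eremophil-11-en-2-one (open form drawn; ring-chain tautomer of the 2,9-hemiketal) | C=C(C)[C@H]1C[C@@]2(C)[C@H](CC(=O)C[C@@H]2C)[C@H](O)[C@@H]1OC(C)=O | intermediate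
23 | tigloyl chloride, (E)-2-methylbut-2-enoyl chloride | C/C=C(\C)C(Cl)=O | starting material
24 | (1S,2R,3R,4aR,5S,8aS)-2-acetoxy-4a,5-dimethyl-7-oxo-3-(prop-1-en-2-yl)decahydronaphthalen-1-yl (E)-2-methylbut-2-enoate (CNP0204573.1) | C=C(C)[C@H]1C[C@@]2(C)[C@H](CC(=O)C[C@@H]2C)[C@H](OC(=O)/C(C)=C/C)[C@@H]1OC(C)=O | target

**Step count:** 15 steps in total. Longest linear sequence: 15 steps from 1 (6, 12 and 23 are bought).

**Steps most likely to fail**

Step 12 (key step). The aluminium Lewis acid may open the bridged ketal at C2–O9 before the ene reaction, and the resulting C2 oxocarbenium ion could react with the prenyl alkene. Alternatively the aldehyde may react without chelation, through the rotamer with O8 anti to O9, which would give the C8 epimer. The fallback sets out from 16 and comes back at 22. 16 is reduced with NaBH4 as in step 10, but carbinol 17 is isolated instead of being cyclised. Its hydroxyl is etherified (NaH, 4-methoxybenzyl chloride, Bu4NI, THF) to the C9 4-methoxybenzyl ether F1. MeI/CaCO3 in aqueous MeCN followed by dilute aq. HCl removes the dithiane and the dimethyl ketal and gives the keto aldehyde F2, which has no acid-labile ketal and an ether oxygen that chelates well. Me2AlCl (2.5 equiv) or MgBr2·OEt2 in CH2Cl2 then closes ring B under chelation control to the hydroxy ketone F3. Acetylation (Ac2O, DMAP) gives the acetate F4, and DDQ in CH2Cl2/pH 7 buffer removes the 4-methoxybenzyl group to give 22.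

Step 15. Acylation may be slow because the axial C9 hydroxyl lies in the concave face and is largely hidden in the hemiketal. That leaves time for base-induced migration of the acetyl group from O8 to O9, followed by tigloylation of the freed O8. The fallback sets out from 20 and comes back at 24, with the order of the two esters inverted. 20 is silylated at O8 (TBSCl, imidazole, DMF) to the silyl ether F5. The ketal is hydrolysed (PPTS, acetone/H2O) to the hydroxy ketone F6, which has no acyl group that could migrate. O9 is tigloylated (23, DMAP, pyridine) to the tiglate F7. HF·pyridine removes the silyl group to give the hydroxy tiglate F8, and the unhindered equatorial C8 hydroxyl is acetylated last (Ac2O, DMAP) to give 24.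

Step 5. The ylide may deprotonate the hindered ketone at C1 instead of adding to it, and the enolate may then expel the C2 silyloxy group. The fallback sets out from 8 and comes back at 11. 8 is converted at −78 °C into the enol triflate F9 (KN(SiMe3)2, PhNTf2, THF). Carbonylation (Pd(OAc)2, PPh3, CO, MeOH, Et3N, DMF) gives the unsaturated methyl ester F10. Conjugate reduction with [(Ph3P)CuH]6 (cat.) and PhSiH3 gives the saturated ester F11 as a mixture at C10. Bu4NF and then DBU in hot toluene remove the silyl group, equilibrate C10 and close the bridged lactone F12, and i-Bu2AlH at −78 °C reduces it to lactol 11.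

**Further compounds**
F1 | step 12 | 2-[(S)-[5,5-dimethoxy-2,3-dimethyl-2-(3-methylbut-2-enyl)cyclohexyl](4-methoxybenzyloxy)methyl]-1,3-dithiane | CC(C)=CC[C@@]1(C)[C@H](CC(OC)(OC)C[C@@H]1C)[C@H](OCc1ccc(OC)cc1)C1SCCCS1
F2 | step 12 | (S)-2-[2,3-dimethyl-2-(3-methylbut-2-enyl)-5-oxocyclohexyl]-2-(4-methoxybenzyloxy)acetaldehyde | CC(C)=CC[C@@]1(C)[C@H](CC(=O)C[C@@H]1C)[C@H](OCc1ccc(OC)cc1)C=O
F3 | step 12 | 8α-hydroxy-9α-(4-methoxybenzyloxy)-10βH-eremophil-11-en-2-one | C=C(C)[C@H]1C[C@@]2(C)[C@H](CC(=O)C[C@@H]2C)[C@H](OCc2ccc(OC)cc2)[C@@H]1O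
F4 | step 12 | 8α-acetoxy-9α-(4-methoxybenzyloxy)-10βH-eremophil-11-en-2-one | C=C(C)[C@H]1C[C@@]2(C)[C@H](CC(=O)C[C@@H]2C)[C@H](OCc2ccc(OC)cc2)[C@@H]1OC(C)=O
F5 | step 15 | 8α-(tert-butyldimethylsilyloxy)-2β-methoxy-2α,9α-epoxy-10βH-eremophil-11-ene | C=C(C)[C@H]1C[C@@]2(C)[C@@H]3C[C@](OC)(C[C@@H]2C)O[C@@H]3[C@@H]1O[Si](C)(C)C(C)(C)C
F6 | step 15 | 8α-(tert-butyldimethylsilyloxy)-9α-hydroxy-10βH-eremophil-11-en-2-one | C=C(C)[C@H]1C[C@@]2(C)[C@H](CC(=O)C[C@@H]2C)[C@H](O)[C@@H]1O[Si](C)(C)C(C)(C)C
F7 | step 15 | 8α-(tert-butyldimethylsilyloxy)-9α-tigloyloxy-10βH-eremophil-11-en-2-one | C=C(C)[C@H]1C[C@@]2(C)[C@H](CC(=O)C[C@@H]2C)[C@H](OC(=O)/C(C)=C/C)[C@@H]1O[Si](C)(C)C(C)(C)C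
F8 | step 15 | 8α-hydroxy-9α-tigloyloxy-10βH-eremophil-11-en-2-one | C=C(C)[C@H]1C[C@@]2(C)[C@H](CC(=O)C[C@@H]2C)[C@H](OC(=O)/C(C)=C/C)[C@@H]1O
F9 | step 5 | 3-(tert-butyldimethylsilyloxy)-5,6-dimethyl-6-(3-methylbut-2-enyl)cyclohex-1-en-1-yl trifluoromethanesulfonate | CC(C)=CC[C@@]1(C)C(OS(=O)(=O)C(F)(F)F)=C[C@@H](O[Si](C)(C)C(C)(C)C)C[C@@H]1C
F10 | step 5 | methyl 3-(tert-butyldimethylsilyloxy)-5,6-dimethyl-6-(3-methylbut-2-enyl)cyclohex-1-ene-1-carboxylate | CC(C)=CC[C@@]1(C)C(C(=O)OC)=C[C@@H](O[Si](C)(C)C(C)(C)C)C[C@@H]1C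
F11 | step 5 | methyl 5-(tert-butyldimethylsilyloxy)-2,3-dimethyl-2-(3-methylbut-2-enyl)cyclohexane-1-carboxylate (C10 epimers) | CC(C)=CC[C@@]1(C)C(C(=O)OC)C[C@@H](O[Si](C)(C)C(C)(C)C)C[C@@H]1C
F12 | step 5 | 2,3-dimethyl-2-(3-methylbut-2-enyl)-6-oxabicyclo[3.2.1]octan-7-one | CC(C)=CC[C@@]1(C)[C@@H]2C[C@H](C[C@@H]1C)OC2=O
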